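The 2H-pyran ring is disconnected between its quaternary carbon C2 (the CMe2 carbon) and the neighbouring vinylic carbon C3. In the forward sense a redox-neutral 1,5-hydride shift/cyclisation turns an isopropyl enol ether that carries an ethynyl group on the adjacent olefinic carbon (C10–O-iPr and C11–C≡CH of a dibenzo[b,f]oxepine) into the fused 2,2-dimethyl-2H-pyran in one operation: the ether methine C–H is traded for the C2–C3 bond. The step exploits the cis arrangement enforced by the oxepine C10=C11 bond and the latent oxocarbenium character of the O–CMe2 carbon. The precursor arises from a dibenzoxepinone by chloroformylation, alkoxide exchange and alkyne homologation; prenylation and O-demethylation finish the synthesis.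

Key step: step 7

Remark: dibenzo[b,f]oxepine locants are used throughout (ring oxygen O5; C10 and C11 are the olefinic carbons; C10 is bonded to the ring that comes from 3-methoxyphenol, C11 to the ring that later carries the prenyl group). The target has no stereocentre, and both pyran double bonds are fixed by the rings.

Step 1
Reactants: 1 2-(2-bromo-4-methoxyphenyl)acetic acid; 2 3-methoxyphenol
Product: 3 2-[4-methoxy-2-(3-methoxyphenoxy)phenyl]acetic acid
Conditions: CuI (10 mol %), N,N-dimethylglycine (20 mol %), Cs2CO3, dioxane, 100 °C
Reagents that add atoms: none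
Why: Copper-catalysed Ullmann diaryl ether synthesis, in which the phenoxide of 2 displaces the only aryl bromide of 1 and the ortho carboxylatomethyl group assists the copper insertion.

Step 2
Reactants: 3 2-[4-methoxy-2-(3-methoxyphenoxy)phenyl]acetic acid
Product: 4 3,7-dimethoxydibenzo[b,f]oxepin-10(11H)-one
Conditions: P2O5/MeSO3H (1:10 w/w, as solvent), 50 °C
Reagents that add atoms: none
Why: Intramolecular Friedel–Crafts acylation should close the seven-membered ring at the position of the 3-methoxyphenoxy ring that is para to the methoxy group and ortho to the ether oxygen, since the only other site within reach lies crowded between the two oxygen substituents.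

Step 3
Reactants: 4 3,7-dimethoxydibenzo[b,f]oxepin-10(11H)-one
Product: 5 2-bromo-3,7-dimethoxydibenzo[b,f]oxepin-10(11H)-one
Conditions: NBS (1.0 equiv), MeCN, 0 °C
Reagents that add atoms: N-bromosuccinimide O=C1CCC(=O)N1Br
Why: Electrophilic aromatic bromination should go to C2 of the ring that bears the CH2 group (ortho to OMe, para to the ring oxygen), because the other alkoxylated ring is now deactivated by the conjugated ketone and C4 is flanked by two oxygen substituents.

Step 4
Reactants: 5 2-bromo-3,7-dimethoxydibenzo[b,f]oxepin-10(11H)-one
Product: 7 2-bromo-10-chloro-3,7-dimethoxydibenzo[b,f]oxepine-11-carbaldehyde, via chlorovinyl iminium chloride 6 (not isolated)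
Conditions: POCl3, DMF, 0 → 70 °C; then H2O, 0 °C
Reagents that add atoms: N,N-dimethylformamide CN(C)C=O; phosphoryl chloride O=P(Cl)(Cl)Cl; water O
Why: Vilsmeier–Haack chloroformylation of an enolisable benzylic ketone should give the β-chlorovinyl aldehyde after hydrolysis of the iminium salt, the bromine at C2 blocking the only arene position activated enough for competing formylation.

Step 5
Reactants: 7 2-bromo-10-chloro-3,7-dimethoxydibenzo[b,f]oxepine-11-carbaldehyde
Product: 8 2-bromo-3,7-dimethoxy-10-(propan-2-yloxy)dibenzo[b,f]oxepine-11-carbaldehyde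
Conditions: NaOiPr (1.1 equiv), THF, 0 °C
Reagents that add atoms: sodium propan-2-olate CC(C)[O-].[Na+]
Why: Nucleophilic vinylic substitution (addition–elimination) on the vinylogous acid chloride should replace the chloride at C10 by isopropoxide, the ring fixing the geometry of the resulting β-alkoxy enal.

Step 6
Reactants: 8 2-bromo-3,7-dimethoxy-10-(propan-2-yloxy)dibenzo[b,f]oxepine-11-carbaldehyde
Product: 9 2-bromo-11-ethynyl-3,7-dimethoxy-10-(propan-2-yloxy)dibenzo[b,f]oxepine
Conditions: TMSCHN2, n-BuLi, THF, −78 °C; then 8, −78 °C → rt
Reagents that add atoms: (trimethylsilyl)diazomethane C[Si](C)(C)C=[N+]=[N-]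
Why: Colvin alkyne homologation with lithiated TMS-diazomethane should convert the non-enolisable aldehyde into the terminal alkyne at low temperature, without an alkoxide medium that could exchange the isopropyl enol ether.

Step 7
Reactants: 9 2-bromo-11-ethynyl-3,7-dimethoxy-10-(propan-2-yloxy)dibenzo[b,f]oxepine
Product: 11 2-bromo-3,7-dimethoxy-10,11-(2,2-dimethyl-2H-pyrano)dibenzo[b,f]oxepine (pyran O1 on C10; pyran C4 on C11), via oxocarbenium alkenylplatinate zwitterion 10 (not isolated)
Conditions: PtI4 (10 mol %), MeCN (anhydrous), 90 °C, sealed tube
Reagents that add atoms: none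
Why: Proposed new method: PtI4 activates the terminal alkyne in the plane of the enyne, and the tertiary C–H of the isopropyl enol ether, held beside the internal alkyne carbon by the ring-fixed C10=C11 bond, delivers hydride to that carbon through a six-membered transition state (1,5-hydride shift), which gives zwitterion 10 with a 2-propylidene oxocarbenium ion and a (Z)-alkenyl–platinum carbon. That carbon then attacks the oxocarbenium carbon, so the bond between the CMe2 carbon and the neighbouring vinylic CH is formed, the 2H-pyran closes in the 6-endo-trig mode and the catalyst is released. The closest known reaction type is the platinum- or gold-catalysed hydroalkylation of terminal alkynes by 1,5-hydride transfer from the α-C–H of dialkyl ethers, and aryl alkyl ethers are known hydride donors in acid-promoted hydride shift/cyclisations onto benzylidene malonates; the pairing of an enol ether donor with a conjugated alkyne acceptor is the untested part. No stereocentre is formed and the cis geometry of the new ring alkene follows from the ring. The step needs hydride transfer to be faster than 5-endo attack of the ether oxygen on the terminal alkyne carbon (furan formation with loss of the isopropyl group) and than alkyne hydration; the doubly methyl-stabilised oxocarbenium ion, the Markovnikov polarisation of the bound alkyne towards its internal carbon, the delocalised and therefore weakly nucleophilic enol ether oxygen and anhydrous conditions should secure this.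

Step 8
Reactants: 11 2-bromo-3,7-dimethoxy-10,11-(2,2-dimethyl-2H-pyrano)dibenzo[b,f]oxepine
Product: 13 di-O-methyl derivative of the target, via aryllithium 12 (not isolated)
Conditions: n-BuLi, THF, −78 °C; then CuBr·SMe2 (10 mol %), prenyl bromide, −78 → 0 °C
Reagents that add atoms: 1-bromo-3-methylbut-2-ene (prenyl bromide) CC(C)=CCBr
Why: Bromine–lithium exchange followed by copper-catalysed allylic substitution at the primary carbon of prenyl bromide (SN2 mode) should install the linear prenyl group, since the substrate offers no acidic or electrophilic site that competes at −78 °C.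

Step 9
Reactants: 13 di-O-methyl derivative of the target
Product: 14 target
Conditions: EtSNa (excess), DMF, 140 °C; then H2O
Reagents that add atoms: none
Why: Nucleophilic (SN2) O-demethylation by ethanethiolate should cleave both aryl methyl ethers, because the thiolate attacks only unhindered methyl carbons and leaves the tertiary O–CMe2 bond, the diaryl ether and the prenyl group alone.

Compound list
1 | 2-(2-bromo-4-methoxyphenyl)acetic acid | COc1ccc(CC(=O)O)c(Br)c1 | starting material
2 | 3-methoxyphenol | COc1cccc(O)c1 | starting material
3 | 2-[4-methoxy-2-(3-methoxyphenoxy)phenyl]acetic acid | COc1cccc(Oc2cc(OC)ccc2CC(=O)O)c1 | intermediate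
4 | 3,7-dimethoxydibenzo[b,f]oxepin-10(11H)-one | O=C1Cc2ccc(OC)cc2Oc2cc(OC)ccc12 | intermediate
5 | 2-bromo-3,7-dimethoxydibenzo[b,f]oxepin-10(11H)-one | O=C1Cc2cc(Br)c(OC)cc2Oc2cc(OC)ccc12 | intermediate
6 | N-[(2-bromo-10-chloro-3,7-dimethoxydibenzo[b,f]oxepin-11-yl)methylidene]-N-methylmethanaminium chloride (not isolated) | C[N+](C)=CC1=C(Cl)c2ccc(OC)cc2Oc2cc(OC)c(Br)cc12.[Cl-] | intermediate
7 | 2-bromo-10-chloro-3,7-dimethoxydibenzo[b,f]oxepine-11-carbaldehyde | O=CC1=C(Cl)c2ccc(OC)cc2Oc2cc(OC)c(Br)cc12 | intermediate
8 | 2-bromo-3,7-dimethoxy-10-(propan-2-yloxy)dibenzo[b,f]oxepine-11-carbaldehyde | O=CC1=C(OC(C)C)c2ccc(OC)cc2Oc2cc(OC)c(Br)cc12 | intermediate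
9 | 2-bromo-11-ethynyl-3,7-dimethoxy-10-(propan-2-yloxy)dibenzo[b,f]oxepine | C#CC1=C(OC(C)C)c2ccc(OC)cc2Oc2cc(OC)c(Br)cc12 | intermediate
10 | zwitterion from 9 after hydride transfer: O-(propan-2-ylidene)oxonium at C10 and (Z)-2-(tetraiodoplatinato)ethenyl group at C11 (not isolated) | CC(C)=[O+]C1=C(/C=C\[Pt-](I)(I)(I)I)c2cc(Br)c(OC)cc2Oc2cc(OC)ccc12 | intermediate
11 | 2-bromo-3,7-dimethoxy-10,11-(2,2-dimethyl-2H-pyrano)dibenzo[b,f]oxepine: 2,2-dimethyl-2H-pyran fused across C10–C11, pyran O1 on C10 and pyran C4 on C11 (the 2-bromo, des-prenyl, di-O-methyl analogue of the target) | Brc1cc2c(cc1OC)Oc1cc(OC)ccc1C1=C2C=CC(C)(C)O1 | intermediate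
12 | 2-lithio derivative of 11, lithium in place of bromine (not isolated) | [Li]c1cc2c(cc1OC)Oc1cc(OC)ccc1C1=C2C=CC(C)(C)O1 | intermediate
13 | di-O-methyl derivative of the target: compound 11 with a 3-methylbut-2-en-1-yl group in place of bromine at C2 | CC(C)=CCc1cc2c(cc1OC)Oc1cc(OC)ccc1C1=C2C=CC(C)(C)O1 | intermediate
14 | target | CC(C)=CCc1cc2c(cc1O)Oc1cc(O)ccc1C1=C2C=CC(C)(C)O1 | target

Total step count: 9. Longest linear sequence: 9 steps (from 1; compound 2 enters in step 1).

Steps most likely to fail

Step 7 (proposed new method). Hydride transfer may be outrun by 5-endo attack of the enol ether oxygen on the platinum-bound alkyne, with loss of the isopropyl group as propene and formation of a furan, or the electron-rich enyne may be hydrated or oligomerised. The fallback keeps the same ring-closing bond but uses known carbenoid chemistry; it sets out from aldehyde 8 and comes back at 11. Aldehyde 8 would be oxidised (NaClO2, NaH2PO4, 2-methylbut-2-ene, t-BuOH/H2O, Pinnick oxidation) to 2-bromo-3,7-dimethoxy-10-(propan-2-yloxy)dibenzo[b,f]oxepine-11-carboxylic acid F1. Oxalyl chloride with catalytic DMF would give the acid chloride F2, and diazomethane in Et2O the diazomethyl ketone F3. Rh2(OAc)4 in CH2Cl2 would then insert the rhodium carbenoid into the tertiary C–H of the isopropyl ether. This insertion next to an ether oxygen is the reaction type known to turn 2-alkoxyaryl diazomethyl ketones into chroman-4-ones, and here it would give the fused 2,2-dimethyl-2,3-dihydro-4H-pyran-4-one F4. Luche reduction (NaBH4, CeCl3·7H2O, MeOH) to the racemic allylic alcohol F5 and PPTS-catalysed dehydration in toluene would return to 11.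

Step 3. Bromination may be unselective between C2 and the ketone-bearing ring, or may take place at the enolisable C11 methylene. The fallback sets the bromine on the simple arene before the rings are assembled; it sets out from 1 and comes back at 5. Acid 1 would be brominated (Br2, AcOH, rt) at the only free position ortho to the methoxy group that is not flanked by bromine, giving 2-(2,5-dibromo-4-methoxyphenyl)acetic acid F6. Ullmann coupling with 2 under the conditions of step 1 should engage the bromide ortho to the carboxylatomethyl group in preference to the electron-rich bromide beside the methoxy group, giving 2-[5-bromo-4-methoxy-2-(3-methoxyphenoxy)phenyl]acetic acid F7. Friedel–Crafts cyclisation as in step 2 would return to 5.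

Step 9. In the hot thiolate medium the prenyl double bond may migrate into conjugation with the ring, or cleavage may stall after the first ether has become a phenoxide. The fallback removes the methyl groups before the prenyl group is present and changes the carbon–carbon coupling; it sets out from 11 and comes back at 14. Bromide 11 would be demethylated with EtSNa in DMF at 140 °C to the bromo diphenol F8. The prenyl group would then be introduced by Stille coupling with tributyl(3-methylbut-2-en-1-yl)stannane and Pd(PPh3)4 (zerovalent palladium) in DMF at 90 °C, which tolerates free phenols, to give 14 directly.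

Further compounds
F1 | step 7 | 2-bromo-3,7-dimethoxy-10-(propan-2-yloxy)dibenzo[b,f]oxepine-11-carboxylic acid | OC(=O)C1=C(OC(C)C)c2ccc(OC)cc2Oc2cc(OC)c(Br)cc12
F2 | step 7 | 2-bromo-3,7-dimethoxy-10-(propan-2-yloxy)dibenzo[b,f]oxepine-11-carbonyl chloride | ClC(=O)C1=C(OC(C)C)c2ccc(OC)cc2Oc2cc(OC)c(Br)cc12
F3 | step 7 | 1-[2-bromo-3,7-dimethoxy-10-(propan-2-yloxy)dibenzo[b,f]oxepin-11-yl]-2-diazoethan-1-one | [N-]=[N+]=CC(=O)C1=C(OC(C)C)c2ccc(OC)cc2Oc2cc(OC)c(Br)cc12
F4 | step 7 | 2-bromo-3,7-dimethoxydibenzo[b,f]oxepine with a 2,2-dimethyl-2,3-dihydro-4H-pyran-4-one fused across C10–C11 (pyran O1 on C10, ketone carbon C4 on C11) | O=C1CC(C)(C)OC2=C1c1cc(Br)c(OC)cc1Oc1cc(OC)ccc21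
F5 | step 7 | racemic allylic alcohol from F4 (OH at pyran C4) | OC1CC(C)(C)OC2=C1c1cc(Br)c(OC)cc1Oc1cc(OC)ccc21
F6 | step 3 | 2-(2,5-dibromo-4-methoxyphenyl)acetic acid | COc1cc(Br)c(CC(=O)O)cc1Br
F7 | step 3 | 2-[5-bromo-4-methoxy-2-(3-methoxyphenoxy)phenyl]acetic acid | COc1cccc(Oc2cc(OC)c(Br)cc2CC(=O)O)c1
F8 | step 9 | bromo diphenol: compound 11 with both methoxy groups replaced by hydroxy groups | Brc1cc2c(cc1O)Oc1cc(O)ccc1C1=C2C=CC(C)(C)O1
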